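The constants used here were chosen freely; what happens was integrated by code.

With a small charge of 20 mM of starting material, I ask how much of it the gas reaches before it goes another way.

starting material 20 mM; gas phase 1.0 mM (held); protic impurity 4.00 mM; time 8.0 min

- amount of target at 8.0 min, in percent of the starting material charged
- the change that raises the amount of target at 8.0 min, in percent of the starting material charged most ("none" if none brings more than 2 percentage points) (alpha / delta / none)
- amount of target at 8.0 min, in percent of the starting material charged, after delta

- alpha: doubling the saturation concentration of gas phase, all else as stated
- delta: doubling the transfer coefficient of step 1, all else as stated

- in percentages every species weighs as the starting material in it: one homo dimer counts as two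
- a step written with two of one species runs at k times the square of its concentration and takes two of it each time
- at the start none of the gas is dissolved
- run time (flask): 8.0 min

    gas phase ⇌ dissolved gas, rate k1*(csat - [dissolved gas]) (k1 = 0.50 s⁻¹, csat = 1.0 mM)
    dissolved gas → decomposed reagent (k2 = 0.024 s⁻¹)
    starting material + dissolved gas → target (k3 = 200 M⁻¹ s⁻¹)
    2 starting material → homo dimer (k4 = 1.9 M⁻¹ s⁻¹)
    starting material → side product (k5 = 0.12 s⁻¹)
    starting material + protic impurity → quenched substrate (k6 = 1.1 M⁻¹ s⁻¹)

I count half-lives, fastest first. Gas entering an empty solution approaches saturation with a half-life of 0.0231 min. But starting material takes dissolved gas up at a pseudo-first-order rate of 4.00 s⁻¹, far above the transfer coefficient of 0.50 s⁻¹. So at the start dissolved gas stays low, and transfer, delivering up to 0.500 mM s⁻¹, is the rate-limiting step for target.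

On the next rung, the first-order step to side product halves starting material in 0.096 min, and at the charge it consumes 2.40 mM s⁻¹, more than transfer delivers. Then come the first half-life of the dimerisation, 0.219 min, that of dissolved gas decomposing, 0.48 min, and that of starting material quenched by the protic impurity held at its charge, 2.6 min. The run of 8.0 min is much longer than the first of these losses, so I expect target to stop growing early.

I therefore carry the gas window, the gas transferred into a nearly empty solution during one first-order lifetime of the starting material: 4.17 mM. The charge does not enter it, so as a share of this charge it gives 20.8 %, which is my figure for the target.

Both changes double the window, to 41.7 %, so that is my figure after delta. Late on, though, with little starting material left, dissolved gas at saturation takes up starting material at 0.200 s⁻¹, faster than the side step's 0.12 s⁻¹. Doubling the saturation concentration doubles that rate, and doubling transfer does not, so I put alpha first.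

The forecast gives 22 % (range 20 % to 25 %), names alpha as best, and gives 30 % after delta (range 27 % to 33 %), less than my doubled window. Its ground is that “dissolved gas stays far below saturation while starting material is high”.

The simulation gives 22.5 %, with alpha best: it gains 12 percentage points against 8 points for delta. After delta the target is 30.5 %, less than my doubled window.

In the flask, starting material drops below 2 % of its charge by 0.290 min, with half of the side-product turnover done by 0.0549 min, and target stands at 22.5 % by 2.00 min. After that, dissolved gas holds at 0.954 mM while its decomposition runs on, reaching 10.7 mM of decomposed reagent at 8.00 min. The window of 4.17 mM stands against 4.50 mM of target in this flask. For the neighbour flask with 34 mM of starting material, the window gives 12.3 %, and the simulation gives 16.2 %, which is 5.51 mM of target.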